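The ratio of loss to time read from Wednesday's flask is 0.0987 h⁻¹: the readings put the loss of the two substrates together at 39.5% of their charge by 4.00 h. We call this the feed, the part of both substrates charged that goes per hour, averaged from the start. It replaces a curve by its mean, so we check the error that makes.

| setting | Sunday's | Wednesday's | flask |
|---|---|---|---|
| left-handed substrate | 0.56 M | 0.56 M | 0.56 M |
| right-handed substrate | 0.56 M | 0.56 M | 0.56 M |
| gas | 180 mM (held) | 180 mM (held) | 180 mM (held) |
| free catalyst | 10 mol% | 10 mol% | 10 mol% |
| precatalyst | 0.52 mol% | 0.26 mol% | 0.52 mol% |
| remark | the very flask that is asked about, followed so far | run made earlier |  |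
| time |  |  | 4.0 h |

Sunday's run (percent of the left-handed substrate and right-handed substrate together charged)

| time / min | left-handed substrate / % | right-handed substrate / % | left-handed product / % |
|---|---|---|---|
| 1.33 | 50.1 | 50.4 | 0.2 |
| 4.00 | 50.5 | 49.2 | 0 |
| 6.00 | 49.3 | 50.1 | 1.0 |
| 10.0 | 49.2 | 50.1 | 1.5 |
| 15.0 | 49.6 | 49.1 | 0.8 |
| 20.0 | 47.6 | 48.9 | 0.8 |

Wednesday's run (percent of the left-handed substrate and right-handed substrate together charged)

| time / h | left-handed substrate / % | right-handed substrate / % | left-handed product / % |
|---|---|---|---|
| 0.333 | 48.2 | 48.5 | 1.6 |
| 0.500 | 47.4 | 49.2 | 3.3 |
| 0.833 | 45.3 | 46.6 | 4.1 |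
| 1.33 | 41.8 | 45.1 | 7.7 |
| 2.50 | 34.3 | 39.6 | 13.6 |
| 4.00 | 26.4 | 34.1 | 20.1 |

(scatter of a reading: 0.5 percentage points)

- free catalyst is single-handed; left-handed substrate and right-handed substrate are mirror images of each other, charged as a racemate, each of them at the stated concentration
- at the start none of partner is dissolved
- the numbers in the tables scatter with a standard deviation of 0.5 percentage points
- steps that have been proposed: left-handed substrate + racemization catalyst <-> right-handed substrate + racemization catalyst; partner + free catalyst + left-handed substrate -> free catalyst + left-handed product; left-handed product <-> right-handed product; gas <-> partner; partner + free catalyst + right-handed substrate -> free catalyst + right-handed product; partner + precatalyst -> racemization catalyst + spent reagent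
- an excess is the difference of the two amounts in percent of their sum
- an excess is below zero if the other one leads

* part of the left-handed substrate and right-handed substrate charged together that has reacted at 4.0 h
* excess of left-handed product over right-handed product in the product at 4.0 h
* excess of right-handed substrate over left-handed substrate among what is left of the two at 4.0 h

At the start no partner is dissolved; it has to come from the gas. The readings of Sunday's flask, the one asked about, give a loss of 3.50% by 20.0 min, and the feed predicts 3.29%. A single reading scatters by 0.5 percentage points, so the two agree. Sunday's flask holds twice the precatalyst of Wednesday's flask, yet these early readings show no clear gain.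

In the middle of Wednesday's flask, at 2.50 h, the feed predicts a loss of 24.7% and the readings give 26.1%. The mean is off by 1.4 points. In Wednesday's flask at that time, left-handed product reads about half of what has gone.

Towards the end of Wednesday's flask the readings put the loss at 0.0893 h⁻¹, with the substrates at 60.5% of their charge. The rate has kept more of the feed than the substrates have kept of their charge, so we read the uptake of gas as partner as the rate-limiting step. For Sunday's flask at 4.0 h we therefore commit to 39.5% reacted.

The forecast reads “This zero order suggests gas supply limits the rate” and gives 39.7% reacted (37.5% to 41.5%), a product excess of 2% (0% to 5%) and a substrate excess of 12% (8.5% to 14%). The flask gives 40.0% reacted, an excess of left-handed product of 3.30% and an excess of right-handed substrate of 12.6%.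

    left-handed substrate + racemization catalyst ⇌ right-handed substrate + racemization catalyst, rate k1*[racemization catalyst]*[left-handed substrate] forward; the back reaction follows from the equilibrium constant (k = 7.92 × 10⁻⁴ L mol⁻¹ s⁻¹)
    partner + free catalyst + left-handed substrate → free catalyst + left-handed product (k = 0.196 L² mol⁻² s⁻¹)
    left-handed product ⇌ right-handed product (k = 1.59 × 10⁻⁴ s⁻¹)
    gas ⇌ partner, rate k4*(csat - [partner]) (kL = 1.79 × 10⁻⁴ s⁻¹)
    partner + free catalyst + right-handed substrate → free catalyst + right-handed product (k = 0.119 L² mol⁻² s⁻¹)
    partner + precatalyst → racemization catalyst + spent reagent (k = 0.00166 L mol⁻¹ s⁻¹)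

The feed of the asked flask comes to 0.100 h⁻¹, and at 4.00 h that flask makes partner 1.01 times as fast as it uses it, each step taken net, with partner at 0.00539 M, far below its saturation concentration of 180 mM. The neighbouring flask, with a quarter of the precatalyst, has 40.0% reacted at 4.00 h, a feed of 0.100 h⁻¹.

The numbers in the tables are calculated on assumed constants; the scatter is artificial.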